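Oak, ash and elm each hold the same 0.50 M of starting material, and you have to say which leaves the highest share of target among target, isomer of the product and third isomer.

| flask | starting material | remark | time |
|---|---|---|---|
| noon | 0.50 M | run made earlier |  |
| autumn | 0.34 M | run made earlier |  |
| dusk | 0.75 M | run made earlier |  |
| oak | 0.50 M | one stirred flow tank at steady state, fed with the mixture as stated, mean residence time 25 min |  |
| ash | 0.50 M | one stirred flow tank at steady state, fed with the mixture as stated, mean residence time 125 min |  |
| elm | 0.50 M | a closed flask charged with all of it at once and left for 25 min | 25 min |

| run | time / min | target / % | isomer of the product / % |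
|---|---|---|---|
| noon | 2.00 | 36 | 33 |
| noon | 4.00 | 31 | 42 |
| noon | 8.00 | 23 | 55 |
| noon | 12.0 | 13 | 61 |
| noon | 25.0 | 10 | 69 |
| autumn | 5.00 | 27 | 46 |
| autumn | 10.0 | 15 | 60 |
| autumn | 15.0 | 14 | 64 |
| autumn | 20.0 | 11 | 69 |
| autumn | 25.0 | 12 | 69 |
| dusk | 5.00 | 28 | 44 |
| dusk | 10.0 | 21 | 59 |
| dusk | 15.0 | 14 | 64 |
| dusk | 20.0 | 11 | 69 |
| dusk | 25.0 | 13 | 70 |

(scatter of a reading: 1.5 percentage points)

- the stated concentrations are those of everything mixed, before any reaction; amounts are the same in each set-up
- what was read earlier has a scatter of 1.5 percentage points, one standard deviation
- the earlier runs were made in a closed, stirred flask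

- the set-up with the highest share of target in all that became target or isomer of the product or third isomer, at the outlet or at the end ("none" if the first two lie within 2 percentage points) (oak / ash / elm / none)
- share of target in all that became target or isomer of the product or third isomer, at the outlet or at the end, oak
- share of target in all that became target or isomer of the product or third isomer, at the outlet or at the end, ash
- share of target in all that became target or isomer of the product or third isomer, at the outlet or at the end, elm

The autumn and dusk runs differ 2.21-fold in charge, yet they read 14 % and 14 % target at 15.0 min, so I use one first-order curve, in percent of charge, for oak, ash and elm. On the fastest rung of the ladder, the noon run at 2.00 min already shows 69.0 % of its charge as target and isomer of the product, with target ahead. On the next rung, target slides toward a plateau, which I read as the mean of the last readings, 11.7 %. The excess over that plateau falls from 24 percentage points at 2.00 min in noon to 2.3 points at 15.0 min in autumn and dusk, a reading that carries the scatter of 1.5 points. That gives a decay rate λ of 0.180 min⁻¹. The relaxation time θ, the mean life of an excess of target, is therefore 5.54 min. Run back to time zero, this curve has an intercept E of 34.9 %, a figure of the curve and not an amount that stands in a flask at that moment.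

Now follow one molecule of excess target in a tank with mean residence time τ. At each instant it either relaxes, at rate 1/θ, or leaves, at rate 1/τ, so its chance of leaving first is θ/(θ+τ). In a closed flask its chance of lasting to time t is exp(−t/θ). I count the unread remainder as third isomer, so a share is plateau plus E times that chance. The top rungs are 25 min for oak and for elm's standing time, and 125 min for ash. My reckoning gives oak 18.0 %, ash 13.1 % and elm 12.1 %. Oak stands above elm because its chance, 18.1 %, exceeds elm's 1.10 %.

The forecast names oak, with oak 18 %, ash 13 % and elm 11.5 %: “Oak is best, because its broad residence-time distribution leaves some early, target-rich material.” My elm figure is the higher of the two.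

The flask gives oak: oak 18.9 %, ash 12.0 %, elm 11.4 %.

    starting material ⇌ target (K = 2.18, k = 0.847 min⁻¹)
    starting material ⇌ isomer of the product (K = 17.7, k = 0.478 min⁻¹)
    starting material ⇌ third isomer (K = 2.20, k = 0.142 min⁻¹)
    starting material ⇌ dormant form (K = 0.415, k = 0.0704 min⁻¹)
    starting material → decomposition product (k = 1.35 × 10⁻⁴ min⁻¹)

Starting material has a forward half-life of 0.82 min toward target, shorter than 1.5 min toward isomer of the product. Yet the equilibrium constant of isomer of the product, 17.7, stands above that of target, 2.18: kinetic against thermodynamic control. With θ at 5.54 min, the tank rule gave 18.0 % for oak against the flask's 18.9 %. For the same flask as elm read at 10 min, the closed-flask rule gives 17.4 % of the charge as target, and that flask holds 18.0 % of its charge as target, a share of 20.1 % among target, isomer of the product and third isomer.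

The runs come from a simulation on assumed constants; scatter was added.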